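Atoms are numbered as in the gibberellane skeleton (C1–C19; C20 is absent) for the target and for every intermediate. "Exo" means the face of ring C turned away from the C15–C16 bridge. The target, number 87 of the gibberellin A series, is gibberellic acid with an additional hydroxyl on C12 and is called 12-hydroxygibberellic acid throughout.

## Analysis of the target

The target 37 is a C19 gibberellin in which a cyclohexene ring A, a cyclopentane ring B and a bicyclo[3.2.1]octane (rings C and D, exocyclic C16=C17) are fused in a row, and a γ-lactone runs from C19 on C4 to the oxygen on C10, so that ring A is itself bridged. There are nine stereocentres (C3, C4, C5, C6, C8, C9, C10, C12, C13), of which four are fully substituted (C4, C8, C10, C13) and six are contiguous around ring B (C4–C5–C6–C8–C9–C10). The lactone bridge lies on the face of ring A opposite to H5, so ring A is trans-fused and the lactone ring cis-fused to ring B along C5–C10, and the C6 carboxyl is trans to C4. Across C8–C9 the C9–C10 bond is anti to C15, and the 12-hydroxyl is cis to the bridgehead 13-hydroxyl, on the exo face and 1,3-syn to the C9–C10 bond. The sensitive groups are the tertiary allylic C10–O bond of the lactone (allylic transposition by soft nucleophiles and base, ionisation in acid), the β-hydroxy lactone at C3–C4 (retro-aldol), the C13 carbinol next to the 1,1-disubstituted alkene (acid-induced rearrangement) and the neopentyl-type C7 carboxyl, whose esters resist hydrolysis. The difficulty is density: two vicinal quaternary carbons on ring A, a third (C8) shared by three rings, and oxygen functions that do not tolerate the same reagents. The plan rests on the five-membered lactone ring C19–O–C10–C5–C4: read as a butenolide (C4=C5) whose γ-carbon C10 already carries C9, it offers C5 as an electrophile to the C6 carbon of an acetate arm on C8, and ring A can afterwards be closed from the other face of the same lactone.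

## Retrosynthetic reasoning

**37 ⇒ 36 ⇒ 34 ⇒ 33 (no skeletal bond cut).** The last operations are kept free of base and of strong nucleophiles. The 12,13-diol is released last from acetonide 36. Until then the ketal ties up the 12-oxygen, which sits 1,3-syn to C10 and would add to any acceptor built there. The 3β-alcohol of 36 is taken from enone 34 by a reagent-controlled reduction, and 34 from the 3-epimer 33, so the ring-A closure does not itself have to deliver the 3β-alcohol.

**33 ⇒ 31 (C3–C4).** C4 is the α-carbon of the lactone and C3 carries oxygen, which is an aldol retron. Cutting here removes ring A and the quaternary C4 in one stroke and leaves a (Z)-enal on C10. In the forward sense the aldehyde is tied to C10 and can reach only one face of the lactone enolate, so C4 is set by the tether; only C3 is open, and it is corrected afterwards.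

**31 ⇒ 30 ⇒ 29 (functional groups).** The enal is stored as its diethyl acetal and the C7 acid as a methyl ester only as long as an ester enolate is needed. The methyl group is removed directly after ring B is made, on 29. Later intermediates contain an enal, an enone or the ring-A allylic lactone, all of which a thiolate would attack, and a C7 ester cannot be saponified at the end without damage to ring A.

**29 ⇒ 26 (C5–C6, key disconnection).** Cutting C5–C6 opens ring B and turns the saturated lactone into an α-methylbutenolide whose C10 is quaternary. The forward reaction is a 5-exo conjugate addition of the C6 ester enolate. It forms ring B and C5, and C6 is brought to the more stable configuration by equilibration. C10 has no hydrogen, so no dienolate can form.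

**26 ⇒ 25 ⇒ 21 + 22 (C10–C1).** The (Z)-alkene comes from alkyne 25 by semihydrogenation, and the alkyne from acetylide addition of 22 to the C10 ketone that is unmasked from lactol 21. The two carbon substituents on C10 could be introduced in either order. A nucleophile enters the C10 carbonyl anti to the quaternary C8, and in the target it is C1 that is anti to C8. The alkynyl group is therefore the one added last, to a ketone that already carries the C5=C4(CH3)–C19 unit. The reverse order would lead to the C10 epimer by the same model.

**21 ⇒ 20 ⇒ 19 ⇒ 17 ⇒ 16 ⇒ 12 + 14 (C9–C10).** The butenolide is attached to C9 as a complete five-carbon unit by conjugate addition of silyloxyfuran 14 to enone 12. A carbon nucleophile must be added to C9 (not a hydrogen), because reagents approach the bicyclic enone from the exo face and the target has C10 exo. The C12 ketone left by this addition is then reduced and the diol protected. The γ-carbon C10 of the butenolide is raised to the ketone oxidation level through silyloxyfuran 20.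

**12 ⇒ 11 ⇒ 9 ⇒ 8 (C13–C16, ring D).** The tertiary C13–O centre, the exocyclic methylene and the enone are unravelled to a propargyl group on C8 and an α′-oxygenated cyclohexenone. The enol carbon C13 attacks the activated alkyne. The bridge can form in only one way, so C13 follows from C8.

**8 ⇒ 7 ⇒ 5 ⇒ 4 ⇒ 1 + 2 (C8–C6 and C8–C15).** The quaternary C8 carries two similar CH2 arms, so it is made stereospecifically and not by face selection. A Claisen rearrangement of the allylic alcohol 5 transfers the configuration of one carbinol carbon, set by an oxazaborolidine reduction of 4, to C8. Enone 4 comes from 1 and 2 by alkylative carbonyl transposition, and allylic oxidation of 7 is then directed to C12.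

## Alternatives that were turned down

**Alternative 1:** Ring C is cut at C8–C14 and C9–C11, with ring B present beforehand as a cyclopentenedione. In the forward key step diene A2 adds to the C8=C9 bond of dienophile A3 and gives the cis-fused dione A1. In A1 quaternary C8 carries the propargyl group, H9 is cis to it as the target requires, and C12/C13 arrive as an enediol bis(silyl ether).
- For it: one cycloaddition of two small achiral pieces builds ring C, the quaternary C8, the C8/C9 relation and both ring-C oxygens. This is clearly shorter than the seven steps that lead to 12 here.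
- Against it: ring B is present at the wrong oxidation pattern. C6 and C10 are ketones and C5 a doubly activated methylene. C6 must later be homologated by one carbon next to quaternary C8 with control of its configuration, C10 must receive a C–C and a C–O bond, and C5 must be joined to C4. The enolisable 1,3-dione blurs the distinction between C6 and C10.
- Against it: A2 and A3 are achiral, so the absolute configuration needs a chiral Lewis acid that discriminates the faces of a 2-substituted enedione.
- Against it: ring D would be closed from the enediol ether onto the alkyne, the same kind of step as step 7 here, so that uncertainty is not avoided.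
- Comparison: Alternative 1 wins on convergence at the start. The chosen strategy brings in all carbons of ring A and of the lactone as two intact units (14 and 22) at the right oxidation level and makes ring B in the step that also sets C5 and C6.

**Alternative 2:** The quaternary C8 is made by cutting C8–C15 together with a bond (C14–C16) that the target does not contain. In the forward key step irradiation of enone A6 with allene A5 gives the head-to-head methylenecyclobutane A4, cis-fused to ring C.
- For it: one photochemical step from a simple enone creates C8 with its acetate arm (as a tert-butyl ester that is orthogonal to later methyl esters) and places C15 and C16 next to the C13 ketone. On step count to a C8 quaternary centre this is stronger than the four steps used here.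
- Against it: the C14–C16 bond has to be broken again and C16 re-attached to C13, so the cyclobutane is a detour of several steps before the 13-carbinol/16-methylene unit exists.
- Against it: A4 has no oxygen at C12 and no handle at C9, which is an unactivated methylene. The two centres that the bicyclic enone 12 controls here (C9 by exo addition, C12 by reduction) have no entry point.
- Against it: the cycloaddition of achiral partners gives a racemate unless an auxiliary, a chiral sensitiser or a resolution is added.
- Comparison: the chosen strategy spends more steps on C8 but obtains it enantiomerically defined by a stereospecific rearrangement, with an enone that serves C9, C12 and ring D.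

**Alternative 3:** Ring A is cut at C4–C5 and re-joined through oxygen. In the forward key step the silyl ketene acetal of a six-membered lactone (C19, C4, C3, C2, C1, O) on a ring-B cyclopentene rearranges through a boat: C4 bonds to C5, the C1–O bond breaks, and the acid A7 results with a C1=C10 alkene.
- For it: a concerted, suprafacial step forms the C4–C5 bond, the quaternary C4 and C5 together. C3 is already in place as a protected alcohol, so no oxidation–reduction correction at C3 is needed. On these points it is stronger than the aldol closure used here, which is reversible and needs two extra steps for C3.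
- Against it: A7 is not yet the target ring A. The 19,10-lactone has to be made by halolactonisation onto C10 and elimination to the C1=C2 alkene, and C6 is at the alcohol level (a silyloxymethyl group) and must be oxidised twice late, next to sensitive functionality.
- Against it: the face of C5 that is attacked is dictated by the configuration of the carbinol carbon C1 in the lactone. That is an additional stereocentre, to be set relative to the bicycle and then destroyed.
- Against it: the ring-B cyclopentene with a tetrasubstituted pattern at C10 has to be built first by other chemistry.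
- Comparison: the chosen strategy keeps C7 and C19 at the acid oxidation level throughout, has the lactone in place from the butenolide stage, and needs no separate construction of ring B.

Key step: step 16

Assumption: in the three oxazaborolidine reductions boron is taken to bind the carbonyl lone pair on the side of the smaller flanking group (alkene larger than CH2 in step 2; fully substituted carbon larger than CH2 or alkenyl CH in steps 10 and 21).

## Route

Step 1
Reactants: 1 3-ethoxycyclohex-2-en-1-one; 2 3-bromoprop-1-yne
Product: 4 3-(prop-2-yn-1-yl)cyclohex-2-en-1-one, via bromomagnesium alkoxide adduct 3 (not isolated)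
Conditions: 2, Mg, HgCl2 (cat.), Et2O, 0 °C; then 1, −20 → 0 °C; then 1 M HCl, THF, rt
Reagents that add atoms: water, O
Why: Stork–Danheiser transposition: the propargyl/allenyl Grignard reagent adds 1,2 to the vinylogous ester through its γ-carbon (SE2′), and aqueous acid hydrolyses the enol ether of 3 and eliminates water to give the transposed enone. No stereocentre is formed.

Step 2
Reactants: 4 3-(prop-2-yn-1-yl)cyclohex-2-en-1-one
Product: 5 (1R)-3-(prop-2-yn-1-yl)cyclohex-2-en-1-ol
Conditions: (S)-2-methyl-CBS-oxazaborolidine (20 mol %), catecholborane, toluene, −78 °C; MeOH; aq. NaOH wash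
Reagents that add atoms: none
Why: Corey–Bakshi–Shibata reduction: 1,2-reduction with the alkene as the large group, so that the (S)-catalyst should deliver hydride to the face that gives the (R)-alcohol; catecholborane does not hydroborate the alkyne at this temperature. This carbinol centre is the source of all absolute configuration in the route.

Step 3
Reactants: 5 (1R)-3-(prop-2-yn-1-yl)cyclohex-2-en-1-ol
Product: 7 methyl [(1S)-1-(prop-2-yn-1-yl)cyclohex-2-en-1-yl]acetate, via mixed ketene acetal 6 (not isolated)
Conditions: MeC(OMe)3, EtCO2H (cat.), xylene, 140 °C, −MeOH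
Reagents that add atoms: trimethyl orthoacetate, CC(OC)(OC)OC
Why: Johnson–Claisen rearrangement: orthoester exchange and loss of methanol give ketene acetal 6, which rearranges [3,3]. In the ring the shift is necessarily suprafacial, so the C8–C6 bond forms on the face that carried the oxygen; the (R)-carbinol is translated into the (S)-quaternary centre C8 and the alkene moves to C9=C11.

Step 4
Reactants: 7 methyl [(1S)-1-(prop-2-yn-1-yl)cyclohex-2-en-1-yl]acetate
Product: 8 methyl [(1S)-4-oxo-1-(prop-2-yn-1-yl)cyclohex-2-en-1-yl]acetate
Conditions: CrO3, 3,5-dimethylpyrazole, CH2Cl2, −20 °C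
Reagents that add atoms: chromium trioxide, O=[Cr](=O)=O
Why: Allylic oxidation with the CrO3–3,5-dimethylpyrazole complex (hexavalent chromium): C12 is the only allylic carbon that bears hydrogen (C8 is quaternary), and oxygen transfer to the other end of the allyl system (C9) is hindered by the adjacent quaternary centre, so the enone should be C12(=O)–C11=C9. The propargylic CH2 is neopentyl and should react more slowly.

Step 5
Reactants: 8 methyl [(1S)-4-oxo-1-(prop-2-yn-1-yl)cyclohex-2-en-1-yl]acetate
Product: 9 methyl [5-hydroxy-4-oxo-1-(prop-2-yn-1-yl)cyclohex-2-en-1-yl]acetate (C8 as in 8; both C13 epimers)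
Conditions: LiN(i-Pr)2 (commercial solution), THF, −78 °C; 2-(phenylsulfonyl)-3-phenyloxaziridine, −78 °C; aq. NH4Cl
Reagents that add atoms: 2-(phenylsulfonyl)-3-phenyloxaziridine, O=S(=O)(c1ccccc1)N1OC1c1ccccc1
Why: Kinetic enolisation of the ketone at C13 (its only α-hydrogens, the γ-carbon C8 being quaternary; the ester is much less acidic) and hydroxylation of the enolate with the N-sulfonyloxaziridine (Davis oxidation). The configuration at C13 is irrelevant, as this carbon becomes trigonal in step 6.

Step 6
Reactants: 9 methyl [5-hydroxy-4-oxo-1-(prop-2-yn-1-yl)cyclohex-2-en-1-yl]acetate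
Product: 11 methyl [4-(tert-butyldimethylsilyloxy)-1-(prop-2-yn-1-yl)-5-(triethylsilyloxy)cyclohexa-2,4-dien-1-yl]acetate, via triethylsilyl ether 10 (not isolated)
Conditions: Et3SiOTf, Et3N, CH2Cl2, −78 °C; then t-BuMe2SiOTf, −78 → 0 °C
Reagents that add atoms: triethylsilyl trifluoromethanesulfonate, CC[Si](CC)(CC)OS(=O)(=O)C(F)(F)F; tert-butyldimethylsilyl trifluoromethanesulfonate, CC(C)(C)[Si](C)(C)OS(=O)(=O)C(F)(F)F
Why: The alcohol is silylated first at −78 °C; the second silyl triflate with triethylamine then enolises the α′-silyloxy enone 10 (soft enolisation) towards C13, the only enolisable position, to give the 2,3-bis(silyloxy)diene. The ester is not enolised under these conditions.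

Step 7
Reactants: 11 methyl [4-(tert-butyldimethylsilyloxy)-1-(prop-2-yn-1-yl)-5-(triethylsilyloxy)cyclohexa-2,4-dien-1-yl]acetate
Product: 12 methyl [6-methylidene-4-oxo-5-(triethylsilyloxy)bicyclo[3.2.1]oct-2-en-1-yl]acetate (rings C and D; C8 and C13 as in 37)
Conditions: Ph3PAuCl (5 mol %), AgBF4 (5 mol %), toluene/MeOH 10:1, rt
Reagents that add atoms: none
Why: Proposed new method: the cationic monovalent gold complex activates the alkyne, and C13 of the electron-rich C12=C13 bis(silyloxy)alkene attacks C16 in a 5-exo-dig sense (attack through C12 would need a six-membered ring and would leave a non-conjugated oxocarbenium ion); methanol then removes the tert-butyldimethylsilyl group from the conjugated oxocarbenium ion and protonates the vinylgold species, which leaves the enone, the C13 triethylsilyl ether and the exocyclic methylene, with C13 forced by the bridge into the configuration fixed by C8. The closest known reaction type is the gold-catalysed 5-exo-dig carbocyclisation (Conia-ene type) of silyl enol ethers onto terminal alkynes, including 2-silyloxydienes of 4-propargylcyclohex-2-enones; it has not been shown for an enol carbon that itself bears a silyloxy group.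

Step 8
Reactants: 13 3-methylfuran-2(5H)-one
Product: 14 3-methyl-2-(trimethylsilyloxy)furan
Conditions: Me3SiOTf, Et3N, Et2O, 0 °C; distillation
Reagents that add atoms: trimethylsilyl trifluoromethanesulfonate, C[Si](C)(C)OS(=O)(=O)C(F)(F)F
Why: Soft enolisation of the butenolide (silylation of the carbonyl oxygen, loss of the γ-proton) gives the aromatic 2-silyloxyfuran.

Step 9
Reactants: 12 methyl [6-methylidene-4-oxo-5-(triethylsilyloxy)bicyclo[3.2.1]oct-2-en-1-yl]acetate; 14 3-methyl-2-(trimethylsilyloxy)furan
Product: 16 methyl [6-methylidene-2-(4-methyl-5-oxo-2,5-dihydrofuran-2-yl)-4-oxo-5-(triethylsilyloxy)bicyclo[3.2.1]octan-1-yl]acetate (butenolide exo on C9; both C10 epimers), via trimethylsilyl enol ether 15 (not isolated)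
Conditions: Me3SiOTf (20 mol %), CH2Cl2, −78 °C; then AcOH/THF/H2O, 0 °C
Reagents that add atoms: none
Why: Vinylogous Mukaiyama–Michael addition: the silyloxyfuran reacts through its C5 (the future C10) with the silyl-triflate-activated enone; C9 is attacked on the exo face of the bicyclo[3.2.1]octenone (the side of the one-carbon bridge C14), which places C10 anti to C15 as in the target. The configuration at C10 is not controlled and is erased in step 12; mild acid cleaves enol ether 15.

Step 10
Reactants: 16 methyl [6-methylidene-2-(4-methyl-5-oxo-2,5-dihydrofuran-2-yl)-4-oxo-5-(triethylsilyloxy)bicyclo[3.2.1]octan-1-yl]acetate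
Product: 17 methyl [4-hydroxy-6-methylidene-2-(4-methyl-5-oxo-2,5-dihydrofuran-2-yl)-5-(triethylsilyloxy)bicyclo[3.2.1]octan-1-yl]acetate (12-hydroxyl cis to the 13-oxygen)
Conditions: (R)-2-methyl-CBS-oxazaborolidine (1 equiv), catecholborane, toluene/CH2Cl2, −78 → −40 °C; MeOH
Reagents that add atoms: none
Why: Corey–Bakshi–Shibata reduction under reagent control: the fully substituted C13 is the large group and the C11 methylene the small one, so the (R)-catalyst should deliver hydride to the carbonyl face turned towards the C15–C16 bridge and give the 12-hydroxyl cis to the 13-oxygen and syn to the C9 substituent. The substrate supports this sense, because the opposite (axial) trajectory runs into the syn-axial C9 substituent; catecholborane leaves the butenolide and the alkene alone.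

Step 11
Reactants: 17 methyl [4-hydroxy-6-methylidene-2-(4-methyl-5-oxo-2,5-dihydrofuran-2-yl)-5-(triethylsilyloxy)bicyclo[3.2.1]octan-1-yl]acetate
Product: 19 methyl [4,5-(isopropylidenedioxy)-6-methylidene-2-(4-methyl-5-oxo-2,5-dihydrofuran-2-yl)bicyclo[3.2.1]octan-1-yl]acetate, via free diol 18 (not isolated)
Conditions: camphorsulfonic acid (cat.), MeOH, 0 °C → rt; evaporate; Me2C(OMe)2, acetone, rt; Et3N
Reagents that add atoms: 2,2-dimethoxypropane, COC(C)(C)OC
Why: Acid methanolysis removes the tertiary triethylsilyl ether, and the cis-diol 18 (O12 axial, O13 equatorial on ring C) is closed to the five-membered isopropylidene ketal by acetal exchange. The ketal ties up the 12-oxygen, which lies 1,3-syn to C10 and would otherwise add to the acceptors built on C10 later.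

Step 12
Reactants: 19 methyl [4,5-(isopropylidenedioxy)-6-methylidene-2-(4-methyl-5-oxo-2,5-dihydrofuran-2-yl)bicyclo[3.2.1]octan-1-yl]acetate
Product: 20 methyl {4,5-(isopropylidenedioxy)-6-methylidene-2-[4-methyl-5-(triisopropylsilyloxy)furan-2-yl]bicyclo[3.2.1]octan-1-yl}acetate
Conditions: i-Pr3SiOTf, Et3N, CH2Cl2, 0 °C
Reagents that add atoms: triisopropylsilyl trifluoromethanesulfonate, CC(C)[Si](C(C)C)(C(C)C)OS(=O)(=O)C(F)(F)F
Why: As in step 8: soft enolisation converts the butenolide into the 2-silyloxyfuran and removes the uncontrolled stereocentre at C10; the ester does not enolise under these conditions.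

Step 13
Reactants: 20 methyl {4,5-(isopropylidenedioxy)-6-methylidene-2-[4-methyl-5-(triisopropylsilyloxy)furan-2-yl]bicyclo[3.2.1]octan-1-yl}acetate
Product: 21 methyl [2-(2-hydroxy-4-methyl-5-oxo-2,5-dihydrofuran-2-yl)-4,5-(isopropylidenedioxy)-6-methylidenebicyclo[3.2.1]octan-1-yl]acetate (lactol; both C10 epimers)
Conditions: dimethyldioxirane (1.05 equiv), acetone/CH2Cl2, −78 °C; aq. NH4Cl
Reagents that add atoms: dimethyldioxirane, CC1(C)OO1
Why: Electrophilic oxidation of the 2-silyloxyfuran by the dioxirane at the C10=C5 bond, followed by loss of the silyl group, gives the γ-hydroxybutenolide, the ring tautomer of the (Z)-4-oxo-2-enoic acid. The furan is far more electron-rich than the 1,1-disubstituted alkene, so one equivalent at −78 °C should be selective.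

Step 14
Reactants: 21 methyl [2-(2-hydroxy-4-methyl-5-oxo-2,5-dihydrofuran-2-yl)-4,5-(isopropylidenedioxy)-6-methylidenebicyclo[3.2.1]octan-1-yl]acetate; 22 3,3-diethoxyprop-1-yne
Product: 25 methyl {2-[2-(3,3-diethoxyprop-1-yn-1-yl)-4-methyl-5-oxo-2,5-dihydrofuran-2-yl]-4,5-(isopropylidenedioxy)-6-methylidenebicyclo[3.2.1]octan-1-yl}acetate (C10 as in 37), via lithium keto carboxylate 23 (not isolated), via hydroxy acid 24 (not isolated)
Conditions: 22 (4 equiv), n-BuLi, THF, −78 °C; CeCl3, −78 °C; then 21, −78 °C; AcOH, −78 °C → rt
Reagents that add atoms: none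
Why: Addition of an organocerium acetylide to a γ-hydroxybutenolide: the first equivalent deprotonates the lactol, which opens to the (Z)-keto carboxylate 23; the slender, weakly basic cerium acetylide then adds to the C10 ketone, and acidification closes hydroxy acid 24 to the butenolide. Felkin–Anh control sets C10: the bulky alkenyl group sits outside near H9, the carbonyl oxygen points over ring C, and the nucleophile enters anti to C8, which puts C1 anti to C8 and the oxygen anti to H9 as in the target; with the roles of the two carbon groups exchanged the same model leads to the C10 epimer, which is why the alkyne is brought in last.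

Step 15
Reactants: 25 methyl {2-[2-(3,3-diethoxyprop-1-yn-1-yl)-4-methyl-5-oxo-2,5-dihydrofuran-2-yl]-4,5-(isopropylidenedioxy)-6-methylidenebicyclo[3.2.1]octan-1-yl}acetate
Product: 26 methyl {2-[2-[(1Z)-3,3-diethoxyprop-1-en-1-yl]-4-methyl-5-oxo-2,5-dihydrofuran-2-yl]-4,5-(isopropylidenedioxy)-6-methylidenebicyclo[3.2.1]octan-1-yl}acetate
Conditions: H2 (1 atm), Pd/CaCO3 poisoned with Pb(OAc)2 (Lindlar catalyst), quinoline, EtOAc, rt
Reagents that add atoms: none
Why: Lindlar semihydrogenation: syn addition of one equivalent of hydrogen gives the (Z)-alkene; the poisoned catalyst should leave the 1,1-disubstituted alkene and the conjugated, trisubstituted butenolide alkene untouched.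

Step 16
Reactants: 26 methyl {2-[2-[(1Z)-3,3-diethoxyprop-1-en-1-yl]-4-methyl-5-oxo-2,5-dihydrofuran-2-yl]-4,5-(isopropylidenedioxy)-6-methylidenebicyclo[3.2.1]octan-1-yl}acetate
Product: 29 3,4-seco-12-hydroxygibberellic acid 12,13-acetonide 3-(diethyl acetal) 7-methyl ester (1Z; 4-methyl trans to C6), via potassium ester enolate 27 (not isolated), via potassium lactone enolate 28 (not isolated)
Conditions: KN(SiMe3)2 (1.15 equiv), THF, −78 → −20 °C; t-BuOH, 0 °C; aq. NH4Cl
Reagents that add atoms: none
Why: KN(SiMe3)2 removes a C6–H of the ester (the only acidic C–H: C10 is quaternary, so no γ-deprotonation of the butenolide can compete) to give enolate 27, which adds to C5, the β-carbon of the butenolide, and the resulting lactone enolate 28 is protonated at C4. The closest known reaction type is the intramolecular Michael addition of ester enolates to butenolides and other unsaturated lactones, which gives cis-fused bicyclic lactones. Ring B closes in the 5-exo-trig mode (C4=C5 is exocyclic to the forming ring), which the Baldwin rules favour, whereas 1,2-attack on the lactone carbonyl C19 would give a strained bridged tetrahedral intermediate that can only revert or open to a seven-membered β-keto ester. C5: the C6 nucleophile is tied through C8 to C9 and can reach only the butenolide face that carries C9, so H5 ends up cis to C1 as a five-five fusion demands, and the configuration of C10 (step 14) thus dictates C5. C6: equilibration through the reversible addition and through potassium tert-butoxide in tert-butanol should place the ester trans to C4 on ring B, the less hindered arrangement and that of the target. C4: protonation under the same equilibrating conditions should give the methyl group trans to C6, and this centre is made trigonal again in step 19, so it is of no consequence. The step needs site selectivity (secured by the absence of any other enolisable position), 1,4- over 1,2-addition (secured by ring size and reversibility) and control of C5 and C6 (secured by the fusion and by equilibration).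

Step 17
Reactants: 29 3,4-seco-12-hydroxygibberellic acid 12,13-acetonide 3-(diethyl acetal) 7-methyl ester
Product: 30 3,4-seco-12-hydroxygibberellic acid 12,13-acetonide 3-(diethyl acetal) (free C7 acid)
Conditions: n-PrSLi (from n-PrSH and n-BuLi), HMPA, rt; AcOH, pH 5 buffer
Reagents that add atoms: none
Why: SN2 demethylation by the thiolate at the methyl carbon, which does not depend on access to the hindered acyl carbon C7. It is placed here because 29 has no Michael acceptor, and the SN2′ terminus of its allylic C10–O bond (C2) is an unactivated alkene carbon shielded by the acetal carbon; on the enal, the enone or the final ring-A lactone a thiolate would add or displace.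

Step 18
Reactants: 30 3,4-seco-12-hydroxygibberellic acid 12,13-acetonide 3-(diethyl acetal)
Product: 31 3,4-seco-12-hydroxygibberellic acid 12,13-acetonide 3-aldehyde ((1Z)-enal on C10; free C7 acid)
Conditions: pyridinium p-toluenesulfonate (cat.), acetone/H2O 10:1, rt
Reagents that add atoms: water, O
Why: Acid-catalysed hydrolysis of the allylic acetal through a stabilised oxocarbenium ion, under conditions that leave the ring-fused acetonide and the lactone intact. A short reaction time at room temperature should preserve the (Z)-geometry, which is required for ring closure.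

Step 19
Reactants: 31 3,4-seco-12-hydroxygibberellic acid 12,13-acetonide 3-aldehyde
Product: 33 3-epi-12-hydroxygibberellic acid 12,13-acetonide (3α-hydroxyl), via dilithium enolate 32 (not isolated)
Conditions: LiN(SiMe3)2 (2.3 equiv), THF, −78 °C; AcOH, −78 °C
Reagents that add atoms: none
Why: Intramolecular aldol addition (6-enolexo-exo-trig): the second equivalent of base forms the lactone enolate 32 (the carboxylate α-carbon C6 is not deprotonated), and the aldehyde, tied to C10, can reach only the enolate face syn to C1, which sets C4 with the methyl group on the side of ring B. With lithium a closed, chelated (Zimmerman–Traxler-type) transition state places the aldehyde oxygen next to the enolate oxygen and should lead to the 3α-alcohol (O3 gauche to C19); this centre is corrected in steps 20 and 21.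

Step 20
Reactants: 33 3-epi-12-hydroxygibberellic acid 12,13-acetonide
Product: 34 3-dehydro-12-hydroxygibberellic acid 12,13-acetonide (3-oxo-1-ene)
Conditions: Dess–Martin periodinane, NaHCO3, CH2Cl2, 0 °C → rt
Reagents that add atoms: none
Why: Dess–Martin oxidation of the secondary allylic alcohol under buffered, non-basic conditions. The product is a β-keto lactone without an enolisable position (C4 is quaternary), so nothing can epimerise, and base (retro-Claisen cleavage) is avoided.

Step 21
Reactants: 34 3-dehydro-12-hydroxygibberellic acid 12,13-acetonide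
Product: 36 12-hydroxygibberellic acid 12,13-acetonide, via acyloxyborane 35 (not isolated)
Conditions: catecholborane (1.1 equiv), CH2Cl2, 0 °C; then (R)-2-methyl-CBS-oxazaborolidine (1 equiv), catecholborane (2 equiv), −78 → −40 °C; MeOH; pH 4 buffer
Reagents that add atoms: none
Why: The acid is first masked as acyloxyborane 35; the Corey–Bakshi–Shibata reduction then runs under reagent control with quaternary C4 as the large and the alkenyl carbon C2 as the small group, so that the (R)-catalyst should deliver hydride to the face on the side of the lactone bridge and give the 3β-alcohol (3S). Reduction is 1,2, and the borane ester is hydrolysed on work-up.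

Step 22
Reactants: 36 12-hydroxygibberellic acid 12,13-acetonide
Product: 37 12-hydroxygibberellic acid
Conditions: AcOH/H2O 3:1, 40 °C
Reagents that add atoms: none
Why: Acid-catalysed hydrolysis of the isopropylidene ketal with the weakest acid that should do it, because the allylic lactone, the 3-hydroxyl and the C13 carbinol next to the C16 alkene are all acid-sensitive. The bridgehead position of C13 disfavours ionisation there.

## Compound list

1 | 3-ethoxycyclohex-2-en-1-one | CCOC1=CC(=O)CCC1 | starting material
2 | 3-bromoprop-1-yne (propargyl bromide) | C#CCBr | starting material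
3 | bromomagnesium 3-ethoxy-1-(prop-2-yn-1-yl)cyclohex-2-en-1-olate (racemic adduct) | CCOC1=CC(CC#C)(O[Mg]Br)CCC1 | intermediate (not isolated)
4 | 3-(prop-2-yn-1-yl)cyclohex-2-en-1-one | C#CCC1=CC(=O)CCC1 | intermediate
5 | (1R)-3-(prop-2-yn-1-yl)cyclohex-2-en-1-ol | C#CCC1=C[C@H](O)CCC1 | intermediate
6 | (3R)-3-[(1-methoxyethenyl)oxy]-1-(prop-2-yn-1-yl)cyclohex-1-ene (mixed ketene acetal) | C#CCC1=C[C@H](OC(=C)OC)CCC1 | intermediate (not isolated)
7 | methyl [(1S)-1-(prop-2-yn-1-yl)cyclohex-2-en-1-yl]acetate | C#CC[C@]1(CC(=O)OC)CCCC=C1 | intermediate
8 | methyl [(1S)-4-oxo-1-(prop-2-yn-1-yl)cyclohex-2-en-1-yl]acetate | C#CC[C@]1(CC(=O)OC)CCC(=O)C=C1 | intermediate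
9 | methyl [5-hydroxy-4-oxo-1-(prop-2-yn-1-yl)cyclohex-2-en-1-yl]acetate; C8 as in 8, both epimers at the carbinol carbon C13 | C#CC[C@]1(CC(=O)OC)CC(O)C(=O)C=C1 | intermediate
10 | methyl [4-oxo-1-(prop-2-yn-1-yl)-5-(triethylsilyloxy)cyclohex-2-en-1-yl]acetate; C8 as in 8, both C13 epimers | C#CC[C@]1(CC(=O)OC)CC(O[Si](CC)(CC)CC)C(=O)C=C1 | intermediate (not isolated)
11 | methyl [4-(tert-butyldimethylsilyloxy)-1-(prop-2-yn-1-yl)-5-(triethylsilyloxy)cyclohexa-2,4-dien-1-yl]acetate; C8 as in 8 | C#CC[C@]1(CC(=O)OC)CC(O[Si](CC)(CC)CC)=C(O[Si](C)(C)C(C)(C)C)C=C1 | intermediate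
12 | methyl [6-methylidene-4-oxo-5-(triethylsilyloxy)bicyclo[3.2.1]oct-2-en-1-yl]acetate; bridgeheads C8 and C13 as in 37 | C=C1C[C@]2(CC(=O)OC)C[C@@]1(O[Si](CC)(CC)CC)C(=O)C=C2 | intermediate
13 | 3-methylfuran-2(5H)-one | CC1=CCOC1=O | starting material
14 | 3-methyl-2-(trimethylsilyloxy)furan | Cc1ccoc1O[Si](C)(C)C | intermediate
15 | trimethylsilyl enol ether (C11=C12–OSiMe3) of 16; butenolide exo on C9, both C10 epimers | C=C1C[C@]2(CC(=O)OC)C[C@@]1(O[Si](CC)(CC)CC)C(O[Si](C)(C)C)=C[C@H]2C1OC(=O)C(C)=C1 | intermediate (not isolated)
16 | methyl [6-methylidene-2-(4-methyl-5-oxo-2,5-dihydrofuran-2-yl)-4-oxo-5-(triethylsilyloxy)bicyclo[3.2.1]octan-1-yl]acetate; butenolide exo on C9 (anti to C15), both C10 epimers | C=C1C[C@]2(CC(=O)OC)C[C@@]1(O[Si](CC)(CC)CC)C(=O)C[C@H]2C1OC(=O)C(C)=C1 | intermediate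
17 | methyl [4-hydroxy-6-methylidene-2-(4-methyl-5-oxo-2,5-dihydrofuran-2-yl)-5-(triethylsilyloxy)bicyclo[3.2.1]octan-1-yl]acetate; 12-hydroxyl cis to the 13-oxygen and syn to the C9 substituent, both C10 epimers | C=C1C[C@]2(CC(=O)OC)C[C@@]1(O[Si](CC)(CC)CC)[C@@H](O)C[C@H]2C1OC(=O)C(C)=C1 | intermediate
18 | methyl [4,5-dihydroxy-6-methylidene-2-(4-methyl-5-oxo-2,5-dihydrofuran-2-yl)bicyclo[3.2.1]octan-1-yl]acetate (cis-12,13-diol) | C=C1C[C@]2(CC(=O)OC)C[C@@]1(O)[C@@H](O)C[C@H]2C1OC(=O)C(C)=C1 | intermediate (not isolated)
19 | methyl [4,5-(isopropylidenedioxy)-6-methylidene-2-(4-methyl-5-oxo-2,5-dihydrofuran-2-yl)bicyclo[3.2.1]octan-1-yl]acetate (12,13-acetonide; both C10 epimers) | C=C1C[C@]2(CC(=O)OC)C[C@@]1(OC(C)(C)O3)[C@@H]3C[C@H]2C1OC(=O)C(C)=C1 | intermediate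
20 | methyl {4,5-(isopropylidenedioxy)-6-methylidene-2-[4-methyl-5-(triisopropylsilyloxy)furan-2-yl]bicyclo[3.2.1]octan-1-yl}acetate | C=C1C[C@]2(CC(=O)OC)C[C@@]1(OC(C)(C)O3)[C@@H]3C[C@H]2c1cc(C)c(O[Si](C(C)C)(C(C)C)C(C)C)o1 | intermediate
21 | methyl [2-(2-hydroxy-4-methyl-5-oxo-2,5-dihydrofuran-2-yl)-4,5-(isopropylidenedioxy)-6-methylidenebicyclo[3.2.1]octan-1-yl]acetate (γ-hydroxybutenolide; both C10 epimers) | C=C1C[C@]2(CC(=O)OC)C[C@@]1(OC(C)(C)O3)[C@@H]3C[C@H]2C1(O)OC(=O)C(C)=C1 | intermediate
22 | 3,3-diethoxyprop-1-yne | C#CC(OCC)OCC | starting material
23 | lithium (2Z)-2-methyl-4-oxo-4-[C9 of the bicyclic acetonide ester]but-2-enoate (ring-opened form of 21) | C=C1C[C@]2(CC(=O)OC)C[C@@]1(OC(C)(C)O3)[C@@H]3C[C@H]2C(=O)/C=C(/C)C(=O)[O-].[Li+] | intermediate (not isolated)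
24 | (2Z)-4-hydroxy-2-methyl-4-(3,3-diethoxyprop-1-yn-1-yl)-4-[C9 of the bicyclic acetonide ester]but-2-enoic acid; C10 as in 37 | C=C1C[C@]2(CC(=O)OC)C[C@@]1(OC(C)(C)O3)[C@@H]3C[C@H]2[C@](O)(C#CC(OCC)OCC)/C=C(/C)C(=O)O | intermediate (not isolated)
25 | methyl {2-[2-(3,3-diethoxyprop-1-yn-1-yl)-4-methyl-5-oxo-2,5-dihydrofuran-2-yl]-4,5-(isopropylidenedioxy)-6-methylidenebicyclo[3.2.1]octan-1-yl}acetate; C10 as in 37 | C=C1C[C@]2(CC(=O)OC)C[C@@]1(OC(C)(C)O3)[C@@H]3C[C@H]2[C@@]1(C#CC(OCC)OCC)OC(=O)C(C)=C1 | intermediate
26 | methyl {2-[2-[(1Z)-3,3-diethoxyprop-1-en-1-yl]-4-methyl-5-oxo-2,5-dihydrofuran-2-yl]-4,5-(isopropylidenedioxy)-6-methylidenebicyclo[3.2.1]octan-1-yl}acetate (precursor of the key step) | C=C1C[C@]2(CC(=O)OC)C[C@@]1(OC(C)(C)O3)[C@@H]3C[C@H]2[C@@]1(/C=C\C(OCC)OCC)OC(=O)C(C)=C1 | intermediate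
27 | potassium ester enolate of 26 (C6=C7(O−)OMe) | C=C1C[C@]2(C=C([O-])OC)C[C@@]1(OC(C)(C)O3)[C@@H]3C[C@H]2[C@@]1(/C=C\C(OCC)OCC)OC(=O)C(C)=C1.[K+] | intermediate (not isolated)
28 | potassium lactone enolate (C4=C19–O−) of 29; ring B closed | C=C1C[C@]23C[C@@]1(OC(C)(C)O4)[C@@H]4C[C@H]2[C@@]2(/C=C\C(OCC)OCC)OC([O-])=C(C)[C@H]2[C@@H]3C(=O)OC.[K+] | intermediate (not isolated)
29 | 3,4-seco-12-hydroxygibberellic acid 12,13-acetonide 3-(diethyl acetal) 7-methyl ester: rings B, C, D and the 19,10-lactone closed; (1Z)-3,3-diethoxyprop-1-enyl on C10; 4-H with methyl trans to C6 | C=C1C[C@]23C[C@@]1(OC(C)(C)O4)[C@@H]4C[C@H]2[C@@]2(/C=C\C(OCC)OCC)OC(=O)[C@H](C)[C@H]2[C@@H]3C(=O)OC | intermediate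
30 | 3,4-seco-12-hydroxygibberellic acid 12,13-acetonide 3-(diethyl acetal), free C7 acid | C=C1C[C@]23C[C@@]1(OC(C)(C)O4)[C@@H]4C[C@H]2[C@@]2(/C=C\C(OCC)OCC)OC(=O)[C@H](C)[C@H]2[C@@H]3C(=O)O | intermediate
31 | 3,4-seco-12-hydroxygibberellic acid 12,13-acetonide 3-aldehyde ((1Z)-enal on C10), free C7 acid | C=C1C[C@]23C[C@@]1(OC(C)(C)O4)[C@@H]4C[C@H]2[C@@]2(/C=C\C=O)OC(=O)[C@H](C)[C@H]2[C@@H]3C(=O)O | intermediate
32 | dilithium salt of 31 (C7 carboxylate and C4=C19 lactone enolate) | C=C1C[C@]23C[C@@]1(OC(C)(C)O4)[C@@H]4C[C@H]2[C@@]2(/C=C\C=O)OC([O-])=C(C)[C@H]2[C@@H]3C(=O)[O-].[Li+].[Li+] | intermediate (not isolated)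
33 | 3-epi-12-hydroxygibberellic acid 12,13-acetonide (3α-hydroxyl) | C=C1C[C@]23C[C@@]1(OC(C)(C)O4)[C@@H]4C[C@H]2[C@@]12C=C[C@@H](O)[C@@](C)(C(=O)O1)[C@H]2[C@@H]3C(=O)O | intermediate
34 | 3-dehydro-12-hydroxygibberellic acid 12,13-acetonide (3-oxo-1-ene) | C=C1C[C@]23C[C@@]1(OC(C)(C)O4)[C@@H]4C[C@H]2[C@@]12C=CC(=O)[C@@](C)(C(=O)O1)[C@H]2[C@@H]3C(=O)O | intermediate
35 | catechol acyloxyborane of 34 (C7 carboxyl bound to boron) | C=C1C[C@]23C[C@@]1(OC(C)(C)O4)[C@@H]4C[C@H]2[C@@]12C=CC(=O)[C@@](C)(C(=O)O1)[C@H]2[C@@H]3C(=O)OB5Oc6ccccc6O5 | intermediate (not isolated)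
36 | 12-hydroxygibberellic acid 12,13-acetonide | C=C1C[C@]23C[C@@]1(OC(C)(C)O4)[C@@H]4C[C@H]2[C@@]12C=C[C@H](O)[C@@](C)(C(=O)O1)[C@H]2[C@@H]3C(=O)O | intermediate
37 | 12-hydroxygibberellic acid (gibberellic acid with a 12-hydroxyl cis to the 13-hydroxyl; number 87 of the gibberellin A series) | C=C1C[C@]23C[C@@]1(O)[C@@H](O)C[C@H]2[C@@]12C=C[C@H](O)[C@@](C)(C(=O)O1)[C@H]2[C@@H]3C(=O)O | target

## Step count and least certain steps

Total step count: 22. Longest linear sequence: 21 steps (steps 1–7 and 9–22; step 8 prepares 14 in one step from 13).

**Step 7 (Proposed new method).** The likely failure is protodesilylation of the very electron-rich bis(silyloxy)diene by methanol before the carbocyclisation, or C–C bond formation through C12 to a six-membered ring. The fallback uses known chemistry, sets out from 9 and comes back at 12. Compound 9 is silylated (Et3SiCl, imidazole) and its triethylsilyl ether 10 is isolated this time. Bromoboration of the alkyne with 9-bromo-9-borabicyclo[3.3.1]nonane and protonolysis with AcOH should give methyl [1-(2-bromoprop-2-en-1-yl)-4-oxo-5-(triethylsilyloxy)cyclohex-2-en-1-yl]acetate F1. An intramolecular palladium-catalysed α-alkenylation of the ketone enolate (Pd(PPh3)4, KOt-Bu, THF) then joins C13 to C16: zerovalent palladium inserts into the C16–Br bond and the C13 enolate is coupled, which returns to 12.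

**Step 16 (key step).** The likely failure is slow conjugate addition at the β-carbon next to the quaternary C10, so that proton exchange, retro-addition or attack of the enolate on the lactone carbonyl competes, or incomplete equilibration at C6. The fallback sets out from 26 and comes back at 29. A silyl triflate/amine-mediated intramolecular Michael addition (t-BuMe2SiOTf, Et3N, CH2Cl2) works without a free enolate: the ester is converted into its ketene silyl acetal in the flask and adds to the silyl-activated butenolide. The product is the lactone silyl ketene acetal F2 (the 19-O-tert-butyldimethylsilyl ketene acetal of 29). Aqueous acid work-up protonates it to 29, and C6 is equilibrated afterwards with KOt-Bu in t-BuOH.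

**Step 14.** The likely failure is enolisation of the C10 ketone towards C9 by the acetylide (loss of conversion, erosion of C9), transfer of the new C10 alkoxide onto the C7 ester, or insufficient face discrimination at C10. The fallback sets out from 21 and comes back at 25. Lactol 21 is acetylated (Ac2O, pyridine, 4-dimethylaminopyridine) to the pseudo-acetate methyl [2-(2-acetoxy-4-methyl-5-oxo-2,5-dihydrofuran-2-yl)-4,5-(isopropylidenedioxy)-6-methylidenebicyclo[3.2.1]octan-1-yl]acetate F3. Ionisation with Me3SiOTf (CH2Cl2, −78 °C) gives the acyloxocarbenium ion at C10, which is captured by tributyl(3,3-diethoxyprop-1-yn-1-yl)stannane; at this temperature the tertiary pseudo-acetate should ionise faster than the diethyl acetal of the stannane. This route has no basic step, and the nucleophile again enters anti to C8.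

**Step 19.** The likely failure is addition of the amide base to the aldehyde, isomerisation of the (Z)-enal to the (E)-enal (which cannot cyclise) before closure, or retro-aldol on warming. The fallback sets out from 31 and comes back at 33 or at 36. A one-pot silyl ketene acetal formation and Mukaiyama aldol addition (Me3SiOTf, i-Pr2NEt, CH2Cl2, −78 → 0 °C) closes ring A through an open transition state without a metal enolate. It gives the bis-silylated adduct F4 (3-O-trimethylsilyl ether, trimethylsilyl ester; C3 not assigned). Mild acid methanolysis releases 33 or its C3 epimer 36. Compound 33 continues through steps 20 and 21, and 36 goes directly to step 22.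

**Step 22.** The likely failure is acid-induced ionisation of the allylic C10–O bond (migration of the lactone to C2, diene-acid formation), dehydration at C3, or rearrangement of the C13 carbinol/C16 alkene during ketal hydrolysis. The fallback sets out from 34 and comes back at 37. The order of the last two events is reversed: the ketal is hydrolysed on the enone 34 (aqueous AcOH), whose ring A has no allylic alcohol and an electron-poor alkene next to the lactone, to give 3-dehydro-12-hydroxygibberellic acid F5. Conjugate addition of the freed 12-hydroxyl to C1 is reversible under these conditions and must be watched. F5 is then reduced as in step 21 ((R)-2-methyl-CBS-oxazaborolidine, excess catecholborane) to 37.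

Further compounds

F1 | step 7 | methyl [1-(2-bromoprop-2-en-1-yl)-4-oxo-5-(triethylsilyloxy)cyclohex-2-en-1-yl]acetate (C8 as in 8; both C13 epimers) | C=C(Br)C[C@]1(CC(=O)OC)CC(O[Si](CC)(CC)CC)C(=O)C=C1
F2 | step 16 | 19-O-tert-butyldimethylsilyl ketene acetal of 29 (C4=C19 silyl ketene acetal of the tetracyclic lactone ester) | C=C1C[C@]23C[C@@]1(OC(C)(C)O4)[C@@H]4C[C@H]2[C@@]2(/C=C\C(OCC)OCC)OC(O[Si](C)(C)C(C)(C)C)=C(C)[C@H]2[C@@H]3C(=O)OC
F3 | step 14 | methyl [2-(2-acetoxy-4-methyl-5-oxo-2,5-dihydrofuran-2-yl)-4,5-(isopropylidenedioxy)-6-methylidenebicyclo[3.2.1]octan-1-yl]acetate (both C10 epimers) | C=C1C[C@]2(CC(=O)OC)C[C@@]1(OC(C)(C)O3)[C@@H]3C[C@H]2C1(OC(C)=O)OC(=O)C(C)=C1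
F4 | step 19 | 3-O-trimethylsilyl-12-hydroxygibberellic acid 12,13-acetonide trimethylsilyl ester (C3 not assigned) | C=C1C[C@]23C[C@@]1(OC(C)(C)O4)[C@@H]4C[C@H]2[C@@]12C=CC(O[Si](C)(C)C)[C@@](C)(C(=O)O1)[C@H]2[C@@H]3C(=O)O[Si](C)(C)C
F5 | step 22 | 3-dehydro-12-hydroxygibberellic acid (3-oxo-1-ene, free 12,13-diol) | C=C1C[C@]23C[C@@]1(O)[C@@H](O)C[C@H]2[C@@]12C=CC(=O)[C@@](C)(C(=O)O1)[C@H]2[C@@H]3C(=O)O
A1 | alternative 1 | cis-7a-(prop-2-yn-1-yl)-5,6-bis(trimethylsilyloxy)-3a,4,7,7a-tetrahydro-1H-indene-1,3(2H)-dione (enantiomer as in the SMILES) | C#CC[C@@]12C(=O)CC(=O)[C@@H]1CC(O[Si](C)(C)C)=C(O[Si](C)(C)C)C2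
A2 | alternative 1 | 2,3-bis(trimethylsilyloxy)buta-1,3-diene | C=C(O[Si](C)(C)C)C(=C)O[Si](C)(C)C
A3 | alternative 1 | 4-(prop-2-yn-1-yl)cyclopent-4-ene-1,3-dione | C#CCC1=CC(=O)CC1=O
A4 | alternative 2 | tert-butyl (7-methylidene-5-oxobicyclo[4.2.0]octan-1-yl)acetate (cis-fused; enantiomer as in the SMILES) | C=C1C[C@@]2(CC(=O)OC(C)(C)C)CCCC(=O)[C@@H]12
A5 | alternative 2 | propa-1,2-diene (allene) | C=C=C
A6 | alternative 2 | tert-butyl (3-oxocyclohex-1-en-1-yl)acetate | CC(C)(C)OC(=O)CC1=CC(=O)CCC1
A7 | alternative 3 | tetracyclic C19 acid with C1=C10 alkene, 3-O-tert-butyldimethylsilyl ether, C7 as tert-butyldimethylsilyloxymethyl, 12,13-acetonide | C=C1C[C@]23C[C@@]1(OC(C)(C)O4)[C@@H]4C[C@H]2C2=CC[C@H](O[Si](C)(C)C(C)(C)C)[C@@](C)(C(=O)O)[C@H]2[C@@H]3CO[Si](C)(C)C(C)(C)C
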